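The ratio to watch is the fractional loss of starting material per second, late against early, in a flask fed in portions with a solid reagent and a trace of free catalyst.

| flask | starting material | solid reagent | free catalyst | remark | time |
|---|---|---|---|---|---|
| summer | 0.20 mM (in portions, 4) | 0.90 equiv | 0.2 mol% | the very flask that is asked about, followed so far; portions every 6.0 s |  |
| midnight | 0.40 mM (in portions, 4) | 0.90 equiv | 0.2 mol% | run made earlier; portions every 6.0 s |  |
| flask | 0.20 mM (in portions, 4) | 0.900 equiv | 0.2 mol% | the portions of starting material follow each other after 6.0 s, the first at the start | 2.0 min |

| run | time / s | starting material / % | target / % | isomer of the product / % |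
|---|---|---|---|---|
| summer | 10.0 | 47.9 | 2.0 | 0.2 |
| summer | 12.0 | 46.9 | 3.2 | 1.7 |
| summer | 20.0 | 92.6 | 5.8 | 1.4 |
| summer | 40.0 | 81.1 | 14.7 | 4.7 |
| midnight | 10.0 | 45.1 | 4.2 | 0 |
| midnight | 25.0 | 84.0 | 12.8 | 4.3 |
| midnight | 40.0 | 71.4 | 21.2 | 7.3 |
| midnight | 60.0 | 56.8 | 32.6 | 10.4 |
| midnight | 90.0 | 39.3 | 45.9 | 16.9 |
| midnight | 120 | 25.8 | 54.8 | 18.8 |

(readings scatter by 0.5 percentage points)

* why nothing more happens at 2.0 min, or that something still does (for what has run out or reacted, a solid counts together with what of it has only dissolved) (the partner has run out first / all of the starting material has reacted / it is still moving / forward and back rates have come level / no working catalyst is left)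
* conversion of starting material at 2.0 min
* amount of target at 2.0 min, in percent of the starting material charged
* amount of isomer of the product at 2.0 min, in percent of the starting material charged
* amount of target if the flask were left three thousand times as long, in percent of the starting material charged

- solid reagent is a solid; its amount is given per volume of the solution
- at the start none of the solid reagent is in solution
- the reaction counts as stopped when no species that holds the starting material changes by six tenths of a point or more over the second half of the time

Late in the midnight run the starting material loses 0.0140 s⁻¹ of itself, early 0.0108 s⁻¹, so the late loss is faster by a factor 1.30 although c(starting material) has fallen. Read this as saturation: at fixed catalyst, fractional loss times (K + c(starting material)) stays constant. The mean levels of the two stretches, 0.311 mM and 0.130 mM, then give the half-saturation level K = 0.482 mM, a reading that carries the scatter.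

The summer run is your flask, and its last portion is in at 18.0 s. Between 20.0 s and 40.0 s it loses 0.00663 s⁻¹ of itself. If that fraction held (the pseudo-first-order extreme), 47.7% would be left at 2.0 min. If the amount lost per second held (the saturated extreme), 35.1% would be left. I expect the flask nearer the first, because K stands above the mean level of 0.174 mM. Putting the first answer back lowers the mean level to 0.129 mM, which raises the fractional loss and leaves 45.9%. A second round leaves 45.8%, so I commit to a conversion of 54.2%.

The forecast gives 54% conversion, 40% target, 14% isomer of the product and 67% target in the long run. Its answer for the end at 2.0 min is: it is still moving, in its own words “the reaction is still moving”.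

The simulation gives: it is still moving, conversion 53.9%, target 40.0%, isomer of the product 13.9%, and 66.2% target in the long run.

    solid reagent ⇌ partner, rate k1*(cs1 - [partner]) while solid is left; crystals form when [partner] > cs1 (solubility = 0.0500 mM, k = 1.40 s⁻¹)
    target + free catalyst ⇌ isomer of the product + free catalyst, rate k2*[free catalyst]*[target] forward; the back reaction follows from the equilibrium constant (K = 0.360, k = 1.80 × 10⁵ L mol⁻¹ s⁻¹)
    starting material + catalyst intermediate A ⇌ catalyst intermediate B (K = 4700 L mol⁻¹, k = 1.10 × 10⁶ L mol⁻¹ s⁻¹)
    catalyst intermediate B → free catalyst + target (k = 360 s⁻¹)
    partner + free catalyst ⇌ catalyst intermediate A (K = 690 L mol⁻¹, k = 2.40 × 10⁵ L mol⁻¹ s⁻¹)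

From 1.00 min to 2.00 min the flask's simulated levels give a fractional loss of 0.00720 s⁻¹, and K gives 0.00726 s⁻¹. The neighbour charged with 0.080 mM holds the same loadings, so it has 0.400 of the flask's catalyst. Scale the summer loss by that factor and by K, and count from the mean landing time of 9.00 s. Starting from the flask's mean share, this leaves 70.0%, and a second round leaves 70.4%. That neighbour ends with 71% of its starting material left.

All runs are calculated with constants of no real substance; the scatter is artificial.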